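**Plan**
- Retrosynthesis: the 5‑O–S (tosyl) and 3‑O–CH3 bonds are cut last, and the C3–O bond is traced back to a C3–I bond. The pyranone is then opened at O1–C2 (together with C3–I) to an aryl ynone, which is cut at the C4–C3 bond into an aryl aldehyde and an aryl acetylene.
- Enabling feature: O1 of ring C lies between C8a and C2 and can be supplied by a methoxy oxygen. In 3,4,5‑trimethoxyphenol the OH maps onto the C5 oxygen and the three OMe groups onto O1, 8‑OMe and 7‑OMe, so ring A is bought with its full oxygen pattern.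
- Forward: rings A and B come as commercial arenes and are joined through a three‑carbon ynone (formyl carbon = C4, alkyne carbons = C3 and C2). Ring C is then closed by iodocyclisation through the methoxy oxygen.
- Endgame: C3–I is converted to C3–OH, then C3–OMe, and the 5‑sulfonate is removed.
- Stereochemistry: the target has no stereogenic element. The one carbinol centre on the way is made racemic and erased by oxidation.

Key step: step 6

Remark: because the target is achiral, "single enantiomer" is met trivially; alcohol 8 is carried as the racemate.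

**Step 1**
Reactants: 1 3,4,5‑trimethoxyphenol
Product: 2 6‑hydroxy‑2,3,4‑trimethoxybenzaldehyde
Conditions: MgCl2, Et3N, (CH2O)n, MeCN, reflux; 1 M HCl work‑up
Reagents that add atoms: paraformaldehyde (formaldehyde), C=O
Why: Casnati–Skattebøl ortho‑formylation, in which the magnesium phenoxide delivers formaldehyde only to the carbon next to the phenol oxygen (both ortho sites are equivalent, para is blocked) and a second formaldehyde accepts hydride to give the aldehyde.

**Step 2**
Reactants: 2 6‑hydroxy‑2,3,4‑trimethoxybenzaldehyde; 3 4‑methylbenzenesulfonyl chloride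
Product: 4 2‑formyl‑3,4,5‑trimethoxyphenyl 4‑methylbenzenesulfonate
Conditions: Et3N, DMAP (cat.), CH2Cl2, 0 °C to rt
Reagents that add atoms: none
Why: DMAP‑catalysed O‑sulfonylation of a phenol, which should turn the future 5‑oxygen into a non‑nucleophilic sulfonate that tolerates acetylide, oxidant and ICl.

**Step 3**
Reactants: 5 2,4‑dimethoxybenzaldehyde
Product: 6 1‑ethynyl‑2,4‑dimethoxybenzene
Conditions: dimethyl (1‑diazo‑2‑oxopropyl)phosphonate, K2CO3, MeOH, rt
Reagents that add atoms: dimethyl (1‑diazo‑2‑oxopropyl)phosphonate, COP(=O)(OC)C(=[N+]=[N-])C(C)=O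
Why: Seyferth–Gilbert homologation in the Ohira–Bestmann variant, which should convert an aryl aldehyde into the terminal alkyne in one operation under mild carbonate conditions.

**Step 4**
Reactants: 6 1‑ethynyl‑2,4‑dimethoxybenzene; 4 2‑formyl‑3,4,5‑trimethoxyphenyl 4‑methylbenzenesulfonate
Product: 8 racemic 2‑[3‑(2,4‑dimethoxyphenyl)‑1‑hydroxyprop‑2‑yn‑1‑yl]‑3,4,5‑trimethoxyphenyl 4‑methylbenzenesulfonate, via lithium (2,4‑dimethoxyphenyl)acetylide 7 (not isolated)
Conditions: n‑BuLi (1.0 equiv to 6), THF, −78 °C; then 4, −78 °C; sat. aq. NH4Cl at −78 °C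
Reagents that add atoms: none
Why: 1,2‑addition of a lithium acetylide to an aldehyde forms the C4–C3 bond; the carbinol centre arises racemic (it is removed in step 5), and the cold quench should keep the sulfonyl group on the phenol oxygen.

**Step 5**
Reactants: 8 racemic 2‑[3‑(2,4‑dimethoxyphenyl)‑1‑hydroxyprop‑2‑yn‑1‑yl]‑3,4,5‑trimethoxyphenyl 4‑methylbenzenesulfonate
Product: 9 2‑[3‑(2,4‑dimethoxyphenyl)prop‑2‑ynoyl]‑3,4,5‑trimethoxyphenyl 4‑methylbenzenesulfonate
Conditions: activated MnO2 (excess), CH2Cl2, rt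
Reagents that add atoms: none
Why: MnO2 oxidation of a benzylic and propargylic secondary alcohol, which should give the ynone without touching the alkyne, the ethers or the sulfonate.

**Step 6**
Reactants: 9 2‑[3‑(2,4‑dimethoxyphenyl)prop‑2‑ynoyl]‑3,4,5‑trimethoxyphenyl 4‑methylbenzenesulfonate
Product: 11 2‑(2,4‑dimethoxyphenyl)‑3‑iodo‑7,8‑dimethoxy‑4‑oxo‑4H‑chromen‑5‑yl 4‑methylbenzenesulfonate, via O1‑methyl oxonium chloride 10 (not isolated)
Conditions: ICl (1.1 equiv, 1 M in CH2Cl2, slow addition), CH2Cl2, −78 °C; aq. Na2S2O3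
Reagents that add atoms: iodine monochloride, ClI
Why: I+ from ICl activates the triple bond so that positive charge builds on the alkyne carbon bonded to ring B, where the 2,4‑dimethoxyphenyl group stabilises it, and the methoxy oxygen ortho to the ketone adds to that carbon anti to iodine to give oxonium 10, from which chloride removes the methyl group by SN2 as chloromethane. The closest known reaction type is the iodine monochloride cyclisation of 2‑methoxyaryl alkynyl ketones to 3‑iodochromones. Ring C closes 6‑endo‑dig (O1–C2 and C3–I are formed), because 5‑exo attack by the same oxygen, or 5‑endo attack by the ortho‑methoxy group of ring B, would have to occur at the alkyne carbon next to C=O, where positive charge is not supported. No stereocentre is created. Two selectivities are needed: of the two oxygens ortho to the ketone only the flanked methoxy one may attack, which the sulfonate secures because its oxygen lone pairs are withdrawn by sulfur, and the alkyne must react before the arenes, which one equivalent of ICl at −78 °C and the fast intramolecular capture should secure, ring B being further deactivated by conjugation to the ynone.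

**Step 7**
Reactants: 11 2‑(2,4‑dimethoxyphenyl)‑3‑iodo‑7,8‑dimethoxy‑4‑oxo‑4H‑chromen‑5‑yl 4‑methylbenzenesulfonate
Product: 14 2‑(2,4‑dimethoxyphenyl)‑3‑hydroxy‑7,8‑dimethoxy‑4‑oxo‑4H‑chromen‑5‑yl 4‑methylbenzenesulfonate, via C3 chloromagnesium flavone 12 (not isolated), via C3 dimethyl boronate 13 (not isolated)
Conditions: i‑PrMgCl·LiCl (1.1 equiv), THF, −40 °C; B(OMe)3 (3 equiv), −40 to 0 °C; then AcOH, 30% H2O2, 0 °C to rt
Reagents that add atoms: hydrogen peroxide, OO
Why: Iodine–magnesium exchange at the electron‑poor alkenyl iodide should be fast at −40 °C and spare the vinylogous‑ester carbonyl and the aryl sulfonate, and borate capture followed by peroxide oxidation (1,2‑shift from boron to oxygen) is the established way to turn a C3‑metalated flavone into the flavonol.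

**Step 8**
Reactants: 14 2‑(2,4‑dimethoxyphenyl)‑3‑hydroxy‑7,8‑dimethoxy‑4‑oxo‑4H‑chromen‑5‑yl 4‑methylbenzenesulfonate
Product: 15 2‑(2,4‑dimethoxyphenyl)‑3,7,8‑trimethoxy‑4‑oxo‑4H‑chromen‑5‑yl 4‑methylbenzenesulfonate
Conditions: MeI, K2CO3, acetone, reflux
Reagents that add atoms: iodomethane, CI
Why: Williamson O‑methylation of the acidic 3‑hydroxyl, the only free OH in the molecule, under conditions that leave an aryl sulfonate intact.

**Step 9**
Reactants: 15 2‑(2,4‑dimethoxyphenyl)‑3,7,8‑trimethoxy‑4‑oxo‑4H‑chromen‑5‑yl 4‑methylbenzenesulfonate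
Product: 16 5‑hydroxy‑3,7,8,2',4'‑pentamethoxyflavone
Conditions: KOH (4 equiv), THF/H2O, 50 °C; then 1 M HCl
Reagents that add atoms: none
Why: Alkaline hydrolysis of an aryl sulfonate by hydroxide attack at sulfur, eased by the good leaving ability of the phenoxide peri to C4=O; the methyl ethers are inert and the phenoxide formed should shield the pyranone from hydroxide.

**Compound list**
1 | 3,4,5‑trimethoxyphenol | COc1cc(O)cc(OC)c1OC | starting material
2 | 6‑hydroxy‑2,3,4‑trimethoxybenzaldehyde | COc1cc(O)c(C=O)c(OC)c1OC | intermediate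
3 | 4‑methylbenzenesulfonyl chloride | Cc1ccc(S(=O)(=O)Cl)cc1 | starting material
4 | 2‑formyl‑3,4,5‑trimethoxyphenyl 4‑methylbenzenesulfonate | COc1cc(OS(=O)(=O)c2ccc(C)cc2)c(C=O)c(OC)c1OC | intermediate
5 | 2,4‑dimethoxybenzaldehyde | COc1ccc(C=O)c(OC)c1 | starting material
6 | 1‑ethynyl‑2,4‑dimethoxybenzene | C#Cc1ccc(OC)cc1OC | intermediate
7 | lithium (2,4‑dimethoxyphenyl)acetylide | [Li]C#Cc1ccc(OC)cc1OC | intermediate (not isolated)
8 | racemic 2‑[3‑(2,4‑dimethoxyphenyl)‑1‑hydroxyprop‑2‑yn‑1‑yl]‑3,4,5‑trimethoxyphenyl 4‑methylbenzenesulfonate | COc1ccc(C#CC(O)c2c(OC)c(OC)c(OC)cc2OS(=O)(=O)c2ccc(C)cc2)c(OC)c1 | intermediate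
9 | 2‑[3‑(2,4‑dimethoxyphenyl)prop‑2‑ynoyl]‑3,4,5‑trimethoxyphenyl 4‑methylbenzenesulfonate | COc1ccc(C#CC(=O)c2c(OC)c(OC)c(OC)cc2OS(=O)(=O)c2ccc(C)cc2)c(OC)c1 | intermediate
10 | 2‑(2,4‑dimethoxyphenyl)‑3‑iodo‑7,8‑dimethoxy‑1‑methyl‑4‑oxo‑5‑(tosyloxy)‑4H‑chromen‑1‑ium chloride (O1‑methyl oxonium chloride) | COc1ccc(C2=C(I)C(=O)c3c(OS(=O)(=O)c4ccc(C)cc4)cc(OC)c(OC)c3[O+]2C)c(OC)c1.[Cl-] | intermediate (not isolated)
11 | 2‑(2,4‑dimethoxyphenyl)‑3‑iodo‑7,8‑dimethoxy‑4‑oxo‑4H‑chromen‑5‑yl 4‑methylbenzenesulfonate | COc1ccc(-c2oc3c(OC)c(OC)cc(OS(=O)(=O)c4ccc(C)cc4)c3c(=O)c2I)c(OC)c1 | intermediate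
12 | [2‑(2,4‑dimethoxyphenyl)‑7,8‑dimethoxy‑4‑oxo‑5‑(tosyloxy)‑4H‑chromen‑3‑yl]magnesium chloride | COc1ccc(-c2oc3c(OC)c(OC)cc(OS(=O)(=O)c4ccc(C)cc4)c3c(=O)c2[Mg]Cl)c(OC)c1 | intermediate (not isolated)
13 | dimethyl [2‑(2,4‑dimethoxyphenyl)‑7,8‑dimethoxy‑4‑oxo‑5‑(tosyloxy)‑4H‑chromen‑3‑yl]boronate | COc1ccc(-c2oc3c(OC)c(OC)cc(OS(=O)(=O)c4ccc(C)cc4)c3c(=O)c2B(OC)OC)c(OC)c1 | intermediate (not isolated)
14 | 2‑(2,4‑dimethoxyphenyl)‑3‑hydroxy‑7,8‑dimethoxy‑4‑oxo‑4H‑chromen‑5‑yl 4‑methylbenzenesulfonate | COc1ccc(-c2oc3c(OC)c(OC)cc(OS(=O)(=O)c4ccc(C)cc4)c3c(=O)c2O)c(OC)c1 | intermediate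
15 | 2‑(2,4‑dimethoxyphenyl)‑3,7,8‑trimethoxy‑4‑oxo‑4H‑chromen‑5‑yl 4‑methylbenzenesulfonate | COc1ccc(-c2oc3c(OC)c(OC)cc(OS(=O)(=O)c4ccc(C)cc4)c3c(=O)c2OC)c(OC)c1 | intermediate
16 | 5‑hydroxy‑3,7,8,2',4'‑pentamethoxyflavone | COc1ccc(-c2oc3c(OC)c(OC)cc(O)c3c(=O)c2OC)c(OC)c1 | target

**Totals**
Total step count: 9. Longest linear sequence: 8 steps (1 → 2 → 4 → 8 → 9 → 11 → 14 → 15 → 16); the alkyne branch adds one step (5 → 6).

**Steps most likely to fail**

Step 6. The electron‑rich dimethoxyphenyl ring may be iodinated, or ICl may add across the triple bond, before the ether oxygen closes the ring; the oxonium may also demethylate incompletely. The fallback sets out from 9. BCl3 in CH2Cl2 at −78 °C chelates the ketone and should cleave only the methyl ether beside it, giving 2‑[3‑(2,4‑dimethoxyphenyl)prop‑2‑ynoyl]‑3‑hydroxy‑4,5‑dimethoxyphenyl 4‑methylbenzenesulfonate F1. Catalytic DMAP in DMF should then close the free phenol onto the ynone by 6‑endo oxa‑Michael addition to give the 3‑unsubstituted flavone 2‑(2,4‑dimethoxyphenyl)‑7,8‑dimethoxy‑4‑oxo‑4H‑chromen‑5‑yl 4‑methylbenzenesulfonate F2. Deprotonation at C3 with LDA in THF at −78 °C and an iodine quench brings the sequence back to the route at 11.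

Step 7. The C3‑magnesium species may open by β‑elimination of the O1 phenoxide, be protonated to the deiodinated flavone, or the Grignard reagent may add to C4=O before exchange and boron capture are complete. The fallback sets out from 11. Palladium‑catalysed Miyaura borylation (B2pin2, PdCl2(dppf), KOAc, dioxane, 80 °C) avoids a polar organometallic and should give 2‑(2,4‑dimethoxyphenyl)‑7,8‑dimethoxy‑4‑oxo‑3‑(4,4,5,5‑tetramethyl‑1,3,2‑dioxaborolan‑2‑yl)‑4H‑chromen‑5‑yl 4‑methylbenzenesulfonate F3. Oxidation with NaBO3·4H2O in THF/H2O at rt returns to the route at 14.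

Step 4. The new benzylic alkoxide may take over the sulfonyl group from the neighbouring phenol oxygen, the acetylide may attack sulfur, or addition to the doubly ortho‑substituted aldehyde may be slow. The fallback sets out from 4. Pinnick oxidation (NaClO2, NaH2PO4, 2‑methyl‑2‑butene, t‑BuOH/H2O) should give 2,3,4‑trimethoxy‑6‑(tosyloxy)benzoic acid F4. Oxalyl chloride with catalytic DMF in CH2Cl2 converts it into 2,3,4‑trimethoxy‑6‑(tosyloxy)benzoyl chloride F5. Acyl Sonogashira coupling with alkyne 6 (PdCl2(PPh3)2, CuI, Et3N, THF, rt) forms the ynone with no alkoxide intermediate and rejoins the route at 9, so step 5 is not needed.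

**Further compounds**
F1 | step 6 | 2‑[3‑(2,4‑dimethoxyphenyl)prop‑2‑ynoyl]‑3‑hydroxy‑4,5‑dimethoxyphenyl 4‑methylbenzenesulfonate | COc1ccc(C#CC(=O)c2c(O)c(OC)c(OC)cc2OS(=O)(=O)c2ccc(C)cc2)c(OC)c1
F2 | step 6 | 2‑(2,4‑dimethoxyphenyl)‑7,8‑dimethoxy‑4‑oxo‑4H‑chromen‑5‑yl 4‑methylbenzenesulfonate | COc1ccc(-c2cc(=O)c3c(OS(=O)(=O)c4ccc(C)cc4)cc(OC)c(OC)c3o2)c(OC)c1
F3 | step 7 | 2‑(2,4‑dimethoxyphenyl)‑7,8‑dimethoxy‑4‑oxo‑3‑(4,4,5,5‑tetramethyl‑1,3,2‑dioxaborolan‑2‑yl)‑4H‑chromen‑5‑yl 4‑methylbenzenesulfonate | COc1ccc(-c2oc3c(OC)c(OC)cc(OS(=O)(=O)c4ccc(C)cc4)c3c(=O)c2B5OC(C)(C)C(C)(C)O5)c(OC)c1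
F4 | step 4 | 2,3,4‑trimethoxy‑6‑(tosyloxy)benzoic acid | COc1cc(OS(=O)(=O)c2ccc(C)cc2)c(C(=O)O)c(OC)c1OC
F5 | step 4 | 2,3,4‑trimethoxy‑6‑(tosyloxy)benzoyl chloride | COc1cc(OS(=O)(=O)c2ccc(C)cc2)c(C(Cl)=O)c(OC)c1OC
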